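**Retrosynthetic overview**

1. The target is alkannin (S at C1') acylated on the C1' oxygen. The ester with 3-acetoxy-3-methylbutanoic acid is cut last, as a carbodiimide coupling on the free naphthazarin 26.
2. Structural feature: in the 5,8-dihydroxy-1,4-naphthoquinone the ring-fusion carbons C4a and C8a are adjacent and each is flanked by an oxygen-bearing carbon (C5, C8). The benzenoid ring is therefore a symmetric 3,6-dioxygenated benzyne, and C1–C4 with the side chain on C2 are the four carbons of a 3-substituted furan.
3. Key disconnection: C4–C4a and C1–C8a, i.e. 3,6-dimethoxybenzyne (from silyl triflate 18) plus the (S)-furyl silyl ether 10 in a [4+2] cycloaddition.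
4. Ring order: the benzenoid ring is bought as 2,5-dimethoxyphenol; the quinone ring is closed second as an oxygen-bridged 1,4-dihydronaphthalene; the bridge is opened to 1-naphthols, which are oxidised in the same flask at the para position to the quinone, and oxidative demethylation then gives the naphthazarin.
5. C1' is set before the key step by enantioselective reduction of the furan-3-yl ketone 7, made from 3-bromofuran and the Weinreb amide of 4-methylpent-3-enoic acid.

Key step: step 8

Remark: the cycloadduct 20 is carried as the pair of bridgehead epimers and the two regioisomeric naphthols 21 and 22 from bridge opening are not separated, because both elements vanish at quinone 23. Naphthazarin tautomers interconvert rapidly, so drawing the side chain on the quinone ring is a convention.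

**Route**

Step 1
Reactants: 1 4-methylpent-3-enoic acid
Product: 3 N-methoxy-N,4-dimethylpent-3-enamide, via acyl imidazolide 2 (not isolated)
Conditions: 1,1'-carbonyldiimidazole, CH2Cl2, rt; then MeNHOMe·HCl, rt
Reagents that add atoms: N,O-dimethylhydroxylamine hydrochloride, CNOC.Cl
Why: Carboxyl activation as the acyl imidazolide and aminolysis (Weinreb amide synthesis) run under near-neutral conditions, so the β,γ-olefin should stay out of conjugation.

Step 2
Reactants: 4 3-bromofuran; 3 N-methoxy-N,4-dimethylpent-3-enamide
Product: 7 1-(furan-3-yl)-4-methylpent-3-en-1-one, via furan-3-yllithium 5 (not isolated), via lithium hemiaminal alkoxide 6 (not isolated)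
Conditions: n-BuLi, THF, −78 °C; then 3, −78 → −40 °C; 0.5 M HCl, 0 °C
Reagents that add atoms: none
Why: Bromine–lithium exchange gives the 3-lithiofuran (kept below −40 °C to avoid migration to C2), which acylates once on the amide because the chelated adduct 6 survives until the cold quench (Weinreb ketone synthesis).

Step 3
Reactants: 7 1-(furan-3-yl)-4-methylpent-3-en-1-one
Product: 9 (1S)-1-(furan-3-yl)-4-methylpent-3-en-1-ol, via catechol borate ester 8 (not isolated)
Conditions: catecholborane (1.5 equiv), (R)-Me-CBS oxazaborolidine [(3aR)-1-methyl-3,3-diphenyltetrahydro-1H,3H-pyrrolo[1,2-c][1,3,2]oxazaborole, 0.15 equiv], toluene, −78 °C; MeOH, then aq. NaOH wash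
Reagents that add atoms: none
Why: In this Corey–Bakshi–Shibata reduction the ketone binds the ring boron with the furyl group as the large substituent, so hydride should go to the Re face and set C1' as S, while catecholborane at −78 °C should not hydroborate the trisubstituted olefin.

Step 4
Reactants: 9 (1S)-1-(furan-3-yl)-4-methylpent-3-en-1-ol
Product: 10 tert-butyl{[(1S)-1-(furan-3-yl)-4-methylpent-3-en-1-yl]oxy}dimethylsilane
Conditions: TBSCl, imidazole, DMF, rt
Reagents that add atoms: tert-butyldimethylsilyl chloride (TBSCl), CC(C)(C)[Si](C)(C)Cl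
Why: Imidazole-mediated O-silylation of a secondary alcohol is routine and does not touch the C1'–O bond, so the S configuration is retained.

Step 5
Reactants: 11 2,5-dimethoxyphenol
Product: 12 2,5-dimethoxyphenyl propan-2-ylcarbamate
Conditions: i-PrNCO, Et3N (cat.), CH2Cl2, rt
Reagents that add atoms: isopropyl isocyanate, CC(C)N=C=O
Why: Base-catalysed addition of the phenol to the isocyanate (carbamoylation) installs a directing group that can later be removed under mild base.

Step 6
Reactants: 12 2,5-dimethoxyphenyl propan-2-ylcarbamate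
Product: 16 3,6-dimethoxy-2-(trimethylsilyl)phenyl propan-2-ylcarbamate, via N-silyl carbamate 13 (not isolated), via ortho-lithiated carbamate 14 (not isolated), via N,C-disilyl carbamate 15 (not isolated)
Conditions: TBSOTf, TMEDA, Et2O, 0 °C → rt; n-BuLi, TMEDA, −78 °C; TMSCl, −78 °C → rt; aq. NaHSO4
Reagents that add atoms: chlorotrimethylsilane (TMSCl), C[Si](C)(C)Cl
Why: After in-flask N-silylation masks the N–H, directed ortho-metalation occurs at the only free position next to the carbamate, which is also ortho to a methoxy group, and TMSCl traps the aryllithium before an anionic Fries shift; the acidic work-up removes the N-silyl group.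

Step 7
Reactants: 16 3,6-dimethoxy-2-(trimethylsilyl)phenyl propan-2-ylcarbamate
Product: 18 3,6-dimethoxy-2-(trimethylsilyl)phenyl trifluoromethanesulfonate, via silylphenol 17 (not isolated)
Conditions: DBU, Et2NH, MeCN, 40 °C; then PhNTf2, rt
Reagents that add atoms: N-phenylbis(trifluoromethanesulfonimide) (PhNTf2), O=S(=O)(N(c1ccccc1)S(=O)(=O)C(F)(F)F)C(F)(F)F
Why: Amidine-promoted E1cB cleavage of the N-monoalkyl carbamate releases the phenoxide of 17 (the isocyanate is scavenged by Et2NH), and O-triflation in the same flask avoids handling the protodesilylation-prone silylphenol.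

Step 8
Reactants: 18 3,6-dimethoxy-2-(trimethylsilyl)phenyl trifluoromethanesulfonate; 10 tert-butyl{[(1S)-1-(furan-3-yl)-4-methylpent-3-en-1-yl]oxy}dimethylsilane
Product: 20 tert-butyl{[(1S)-1-(5,8-dimethoxy-1,4-dihydro-1,4-epoxynaphthalen-2-yl)-4-methylpent-3-en-1-yl]oxy}dimethylsilane (both bridgehead diastereomers), via 3,6-dimethoxybenzyne 19 (not isolated)
Conditions: 18 (1.3 equiv), CsF (3 equiv), MeCN, rt
Reagents that add atoms: none
Why: Fluoride attacks the trimethylsilyl group of 18 and the neighbouring triflate leaves, releasing aryne 19, whose strained in-plane π bond adds across C2 and C5 of the furan in a concerted suprafacial [4+2] cycloaddition; the closest known reaction type is the fluoride-triggered aryne–furan Diels–Alder reaction of 2-(trimethylsilyl)aryl triflates. The six-membered carbocycle (C1–C4 plus C4a and C8a, the future quinone ring) is closed by this intermolecular cycloaddition, with C4–C4a and C1–C8a formed in one event and the furan oxygen left as a 1,4-bridge. The two bridgehead stereocentres form cis by the suprafacial addition; their sense relative to C1' is not controlled and does not matter, because both are erased at the naphthol stage, while C1' lies outside the reacting atoms and keeps its S configuration. No regiocontrol is needed, since each aryne carbon has an ortho methoxy group and both orientations of the furan give the same constitution. The step does need chemoselectivity for the furan diene over an ene reaction at the prenyl olefin and over fluoride attack on the silyl ether; the high diene reactivity of furan towards arynes and the low solubility and basicity of CsF in acetonitrile at room temperature should secure both.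

Step 9
Reactants: 20 tert-butyl{[(1S)-1-(5,8-dimethoxy-1,4-dihydro-1,4-epoxynaphthalen-2-yl)-4-methylpent-3-en-1-yl]oxy}dimethylsilane
Product: 23 2-[(1S)-1-{[tert-butyl(dimethyl)silyl]oxy}-4-methylpent-3-en-1-yl]-5,8-dimethoxynaphthalene-1,4-dione, via 2-substituted naphthol 21 (not isolated), via 3-substituted naphthol 22 (not isolated)
Conditions: CF3CO2H (cat.), CH2Cl2, 0 °C; evaporate; then ON(SO3K)2 (2.5 equiv), KH2PO4, acetone/H2O, rt
Reagents that add atoms: potassium nitrosodisulfonate ON(SO3K)2, [K+].[K+].[O]N(S(=O)(=O)[O-])S(=O)(=O)[O-]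
Why: Acid-catalysed isomerisation of the 1,4-epoxy-1,4-dihydronaphthalene (protonation of the bridge oxygen, ionisation of a bridgehead C–O bond to an allylic, benzylic cation and proton loss from the carbinol carbon) should give mainly 21 by cleavage of C4–O, where the charge is shared with the substituted C2, and some 22 by cleavage of C1–O, and the Teuber oxidation then delivers oxygen to the free para position of either naphthol, so both converge on the same 2-substituted 1,4-quinone under buffered conditions that spare the silyl ether and the olefin.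

Step 10
Reactants: 23 2-[(1S)-1-{[tert-butyl(dimethyl)silyl]oxy}-4-methylpent-3-en-1-yl]-5,8-dimethoxynaphthalene-1,4-dione
Product: 25 2-[(1S)-1-{[tert-butyl(dimethyl)silyl]oxy}-4-methylpent-3-en-1-yl]-5,8-dihydroxynaphthalene-1,4-dione, via naphthalenetetrone 24 (not isolated)
Conditions: AgO, 6 M HNO3, 1,4-dioxane, rt, a few minutes; then aq. Na2S2O4
Reagents that add atoms: water, O
Why: AgO-mediated oxidative demethylation of the remaining para-dimethoxy ring (water attacks the ipso carbons of the radical cation and methanol leaves) gives tetrone 24, which dithionite reduces by two electrons to the naphthazarin; any silyl ether lost in the acid simply arrives early at 26.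

Step 11
Reactants: 25 2-[(1S)-1-{[tert-butyl(dimethyl)silyl]oxy}-4-methylpent-3-en-1-yl]-5,8-dihydroxynaphthalene-1,4-dione
Product: 26 5,8-dihydroxy-2-[(1S)-1-hydroxy-4-methylpent-3-en-1-yl]naphthalene-1,4-dione (alkannin)
Conditions: HF·pyridine, pyridine, THF, 0 °C → rt
Reagents that add atoms: none
Why: Fluoride-mediated desilylation in a buffered, weakly acidic medium avoids the base-sensitive naphthazarin phenoxides and should be too mild to cyclise the hydroxyl onto the prenyl olefin; the C1'–O bond is not broken.

Step 12
Reactants: 27 3-hydroxy-3-methylbutanoic acid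
Product: 29 3-(acetyloxy)-3-methylbutanoic acid, via mixed anhydride 28 (not isolated)
Conditions: AcCl (neat, excess), 0 °C → rt; evaporate; H2O/THF, rt
Reagents that add atoms: acetyl chloride, CC(=O)Cl
Why: O-Acetylation of a hydroxy acid in neat acetyl chloride acylates the tertiary alcohol without base and so avoids β-elimination; the carboxyl group is acetylated in passing to anhydride 28, which water cleaves far faster than the tertiary ester.

Step 13
Reactants: 26 alkannin; 29 3-(acetyloxy)-3-methylbutanoic acid
Product: 31 (1S)-1-(5,8-dihydroxy-1,4-dioxo-1,4-dihydronaphthalen-2-yl)-4-methylpent-3-en-1-yl 3-(acetyloxy)-3-methylbutanoate, via O-acylisourea 30 (not isolated)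
Conditions: DCC (1.5 equiv), 4-(dimethylamino)pyridine (0.1 equiv), CH2Cl2, 0 °C → rt
Reagents that add atoms: none
Why: In this Steglich esterification the acyl group passes from 30 through the acylpyridinium to the secondary C1' hydroxyl with retention (the C–O bond is untouched), while the two peri-hydroxyls are hydrogen-bonded to the quinone carbonyls and should not compete.

**Compound list**

1 | 4-methylpent-3-enoic acid | CC(C)=CCC(=O)O | starting material
2 | 1-(1H-imidazol-1-yl)-4-methylpent-3-en-1-one (acyl imidazolide) | CC(C)=CCC(=O)n1ccnc1 | intermediate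
3 | N-methoxy-N,4-dimethylpent-3-enamide | CC(C)=CCC(=O)N(C)OC | intermediate
4 | 3-bromofuran | Brc1ccoc1 | starting material
5 | furan-3-yllithium | [Li]c1ccoc1 | intermediate
6 | lithium 1-(furan-3-yl)-1-[methoxy(methyl)amino]-4-methylpent-3-en-1-olate | [Li+].[O-]C(CC=C(C)C)(N(C)OC)c1ccoc1 | intermediate
7 | 1-(furan-3-yl)-4-methylpent-3-en-1-one | CC(C)=CCC(=O)c1ccoc1 | intermediate
8 | 2-{[(1S)-1-(furan-3-yl)-4-methylpent-3-en-1-yl]oxy}-1,3,2-benzodioxaborole | c1ccc2OB(O[C@@H](CC=C(C)C)c3ccoc3)Oc2c1 | intermediate
9 | (1S)-1-(furan-3-yl)-4-methylpent-3-en-1-ol | O[C@@H](CC=C(C)C)c1ccoc1 | intermediate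
10 | tert-butyl{[(1S)-1-(furan-3-yl)-4-methylpent-3-en-1-yl]oxy}dimethylsilane | CC(C)(C)[Si](C)(C)O[C@@H](CC=C(C)C)c1ccoc1 | intermediate
11 | 2,5-dimethoxyphenol | COc1ccc(OC)c(O)c1 | starting material
12 | 2,5-dimethoxyphenyl propan-2-ylcarbamate | COc1ccc(OC)c(OC(=O)NC(C)C)c1 | intermediate
13 | 2,5-dimethoxyphenyl [tert-butyl(dimethyl)silyl](propan-2-yl)carbamate | COc1ccc(OC)c(OC(=O)N(C(C)C)[Si](C)(C)C(C)(C)C)c1 | intermediate
14 | 6-lithio derivative of 13 (lithium on the ring carbon between the carbamate-bearing and the 5-methoxy-bearing carbons) | COc1ccc(OC)c(OC(=O)N(C(C)C)[Si](C)(C)C(C)(C)C)c1[Li] | intermediate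
15 | 3,6-dimethoxy-2-(trimethylsilyl)phenyl [tert-butyl(dimethyl)silyl](propan-2-yl)carbamate | COc1ccc(OC)c(OC(=O)N(C(C)C)[Si](C)(C)C(C)(C)C)c1[Si](C)(C)C | intermediate
16 | 3,6-dimethoxy-2-(trimethylsilyl)phenyl propan-2-ylcarbamate | COc1ccc(OC)c(OC(=O)NC(C)C)c1[Si](C)(C)C | intermediate
17 | 3,6-dimethoxy-2-(trimethylsilyl)phenol (as its amidinium phenoxide) | COc1ccc(OC)c(O)c1[Si](C)(C)C | intermediate
18 | 3,6-dimethoxy-2-(trimethylsilyl)phenyl trifluoromethanesulfonate | COc1ccc(OC)c(OS(=O)(=O)C(F)(F)F)c1[Si](C)(C)C | intermediate
19 | 3,6-dimethoxybenzyne (1,4-dimethoxy-2,3-didehydrobenzene) | COC1=CC=C(OC)C#C1 | intermediate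
20 | tert-butyl{[(1S)-1-(5,8-dimethoxy-1,4-dihydro-1,4-epoxynaphthalen-2-yl)-4-methylpent-3-en-1-yl]oxy}dimethylsilane (pair of bridgehead epimers; bridgeheads left undefined) | CC(C)(C)[Si](C)(C)O[C@@H](CC=C(C)C)C1=CC2OC1c1c(OC)ccc(OC)c12 | intermediate
21 | 2-[(1S)-1-{[tert-butyl(dimethyl)silyl]oxy}-4-methylpent-3-en-1-yl]-5,8-dimethoxynaphthalen-1-ol | CC(C)(C)[Si](C)(C)O[C@@H](CC=C(C)C)c1ccc2c(OC)ccc(OC)c2c1O | intermediate
22 | 3-[(1S)-1-{[tert-butyl(dimethyl)silyl]oxy}-4-methylpent-3-en-1-yl]-5,8-dimethoxynaphthalen-1-ol (minor regioisomer) | CC(C)(C)[Si](C)(C)O[C@@H](CC=C(C)C)c1cc(O)c2c(OC)ccc(OC)c2c1 | intermediate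
23 | 2-[(1S)-1-{[tert-butyl(dimethyl)silyl]oxy}-4-methylpent-3-en-1-yl]-5,8-dimethoxynaphthalene-1,4-dione | CC(C)(C)[Si](C)(C)O[C@@H](CC=C(C)C)C1=CC(=O)c2c(OC)ccc(OC)c2C1=O | intermediate
24 | 2-[(1S)-1-{[tert-butyl(dimethyl)silyl]oxy}-4-methylpent-3-en-1-yl]naphthalene-1,4,5,8-tetrone | CC(C)(C)[Si](C)(C)O[C@@H](CC=C(C)C)C1=CC(=O)C2=C(C1=O)C(=O)C=CC2=O | intermediate
25 | 2-[(1S)-1-{[tert-butyl(dimethyl)silyl]oxy}-4-methylpent-3-en-1-yl]-5,8-dihydroxynaphthalene-1,4-dione | CC(C)(C)[Si](C)(C)O[C@@H](CC=C(C)C)C1=CC(=O)c2c(O)ccc(O)c2C1=O | intermediate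
26 | 5,8-dihydroxy-2-[(1S)-1-hydroxy-4-methylpent-3-en-1-yl]naphthalene-1,4-dione (alkannin) | O[C@@H](CC=C(C)C)C1=CC(=O)c2c(O)ccc(O)c2C1=O | intermediate
27 | 3-hydroxy-3-methylbutanoic acid | CC(C)(O)CC(=O)O | starting material
28 | acetic 3-(acetyloxy)-3-methylbutanoic anhydride | CC(=O)OC(C)(C)CC(=O)OC(C)=O | intermediate
29 | 3-(acetyloxy)-3-methylbutanoic acid | CC(=O)OC(C)(C)CC(=O)O | intermediate
30 | N,N'-dicyclohexyl-O-[3-(acetyloxy)-3-methylbutanoyl]isourea | CC(=O)OC(C)(C)CC(=O)OC(=NC1CCCCC1)NC1CCCCC1 | intermediate
31 | (1S)-1-(5,8-dihydroxy-1,4-dioxo-1,4-dihydronaphthalen-2-yl)-4-methylpent-3-en-1-yl 3-(acetyloxy)-3-methylbutanoate | CC(=O)OC(C)(C)CC(=O)O[C@@H](CC=C(C)C)C1=CC(=O)c2c(O)ccc(O)c2C1=O | target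

**Step count and risks**

Total step count: 13. Longest linear sequence: 9 steps (steps 1, 2, 3, 4, 8, 9, 10, 11, 13).

Steps most likely to fail:

- **Step 10.** The dimethoxy ring of 23 is deactivated by the two quinone carbonyls, so electron transfer to AgO may be slow. The strongly acidic oxidising medium may then degrade the side chain (olefin attack, uncontrolled silyl loss) before demethylation is complete. The fallback sets out from 23 and reverses the electronic bias. Reductive acetylation (Zn dust, Ac2O, pyridine, rt) would give 2-[(1S)-1-{[tert-butyl(dimethyl)silyl]oxy}-4-methylpent-3-en-1-yl]-5,8-dimethoxynaphthalene-1,4-diyl diacetate F1, in which the dimethoxy ring is now the electron-rich one. Oxidative demethylation with (NH4)2Ce(NO3)6 in MeCN/H2O at 0 °C should then give 2-[(1S)-1-{[tert-butyl(dimethyl)silyl]oxy}-4-methylpent-3-en-1-yl]-5,8-dioxo-5,8-dihydronaphthalene-1,4-diyl diacetate F2. Brief methanolysis of the two aryl acetates (K2CO3, MeOH, 0 °C, argon, then acidification) gives the naphthazarin, whose tautomer is 25, where the route is rejoined.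

- **Step 9.** Once the naphthols form, the C1' silyl ether of 21 is ortho-hydroxybenzylic on an electron-rich ring. Acid may ionise it (loss of silanol towards a quinone methide, with erosion of the C1' configuration or elimination) or cleave the silyl group in competition with simple aromatisation. The fallback sets out from 20 and replaces carbocation chemistry by a neutral transition-metal-catalysed isomerisation: [RuCl2(CO)3]2 (cat.) in 1,2-dichloroethane at 60 °C. Here the metal inserts into the allylic bridging C–O bond, and β-hydride elimination and tautomerisation deliver the naphthols without free acid. It comes back to the route at the naphthols 21 and 22, which are oxidised with ON(SO3K)2 to 23 as in the second half of step 9, and makes no compound outside the list (F0).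

- **Step 8.** Fluoride may attack the silyl ether of 10, or the aryne may be released slowly and be lost to side reactions (ene reaction at the prenyl olefin, self-condensation) before the furan captures it. The fallback sets out from 10 and generates the same aryne without fluoride. Purchased 2-bromo-1,4-dimethoxybenzene F3 would be deprotonated between bromine and methoxy by lithium 2,2,6,6-tetramethylpiperidide (LiTMP) in THF at −78 °C to give (2-bromo-3,6-dimethoxyphenyl)lithium F4. On warming F4 loses LiBr to give 19, which is trapped in the flask by 10, so the route is rejoined at 20.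

**Further compounds**

F1 | step 10 | 2-[(1S)-1-{[tert-butyl(dimethyl)silyl]oxy}-4-methylpent-3-en-1-yl]-5,8-dimethoxynaphthalene-1,4-diyl diacetate | CC(C)(C)[Si](C)(C)O[C@@H](CC=C(C)C)c1cc(OC(C)=O)c2c(OC)ccc(OC)c2c1OC(C)=O
F2 | step 10 | 2-[(1S)-1-{[tert-butyl(dimethyl)silyl]oxy}-4-methylpent-3-en-1-yl]-5,8-dioxo-5,8-dihydronaphthalene-1,4-diyl diacetate | CC(C)(C)[Si](C)(C)O[C@@H](CC=C(C)C)c1cc(OC(C)=O)c2C(=O)C=CC(=O)c2c1OC(C)=O
F0 | step 9 | none | none
F3 | step 8 | 2-bromo-1,4-dimethoxybenzene (purchased) | COc1ccc(OC)c(Br)c1
F4 | step 8 | (2-bromo-3,6-dimethoxyphenyl)lithium | COc1ccc(OC)c(Br)c1[Li]
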